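Late in the blue run, from 2.50 min on, [intermediate A]/[starting material] reads steady at 0.791, the exchange ratio, taken here as the mark of a pre-equilibrium between the two species.

| flask | starting material | coupling partner | remark | time |
|---|---|---|---|---|
| blue | 0.40 M | 0.60 equiv | run made earlier |  |
| flask | 0.80 M | 0.600 equiv |  | 20 min |

blue run (percent of the starting material charged)

| time / min | intermediate A / % | product / % | starting material / % |
|---|---|---|---|
| 0.500 | 26.2 | 0.1 | 54.5 |
| 1.00 | 30.8 | 0 | 42.2 |
| 1.50 | 29.9 | 0.2 | 37.8 |
| 2.50 | 26.2 | 2.2 | 32.9 |
| 3.00 | 24.6 | 2.0 | 30.9 |
| 4.00 | 22.1 | 4.0 | 28.4 |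

(scatter of a reading: 0.3 percentage points)



- time, not beyond 20 min, at which the flask holds most intermediate A
- the amount of intermediate A, in percent of the starting material charged, at that time

Freezing that ratio leaves one rate to reckon: how fast the pool of starting material plus intermediate A drains. In the blue run, the pool's rate of fall divided by the squared fraction of starting material reads 0.659 min⁻¹ early and 0.610 min⁻¹ late, so the drain reads as second order. Such a drain makes 1/pool − 1, with the pool as a fraction of the charge, grow with charge times time. The blue run reads 0.370 at 1.00 min. The flask, at twice the charge, is then reckoned to reach 0.740 by that time, which gives a pool of 57.5% and, split by the ratio, 25.4% intermediate A. With the exchange taken as first order, this reckoning keeps the peak near 1.00 min.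

The forecast says 31.3% at 0.57 min: “If every step is bimolecular, doubling concentration halves the timescale and leaves yields unchanged”. The flask gives 25.5% at 0.992 min.

    starting material ⇌ intermediate A (K = 0.740, k = 0.0210 s⁻¹)
    starting material ⇌ intermediate B (K = 2.10, k = 0.00180 s⁻¹)
    coupling partner + intermediate A ⇌ intermediate C (K = 0.720 M⁻¹, k = 0.0970 M⁻¹ s⁻¹)
    coupling partner + intermediate B → intermediate D (k = 0.0230 M⁻¹ s⁻¹)
    coupling partner + intermediate D → product (k = 0.0410 M⁻¹ s⁻¹)
    2 starting material → homo dimer (k = 0.00900 M⁻¹ s⁻¹)

The reckoned height lies close to that result. The exchange of starting material and intermediate A, by this step alone, relaxes with a half-life of 0.234 min, short against 20 min. At 20.0 min the flask holds 5.24% starting material, which the ratio turns into 4.14% intermediate A, against 4.05% found. The neighbour flask with 2.40 equiv of coupling partner peaks lower, at 18.6%. That neighbour flask ends with 6.07% starting material, for which the ratio gives 4.80% intermediate A, and it holds 4.85%.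

Readings and results are simulated with constants of no real substance; noise was put on by code.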